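## The problem

Compound 24 joins two flavan units through a carbon–carbon bond: an upper 2,3-trans-3,4-trans 4-arylflavan-3-ol (rings A, C and B) is bonded from C4 to carbon E2' of the pyrogallol ring E, and E1' of the same ring carries C2 of a lower 2,3-trans-3,4-cis flavan-3,4-diol (rings D and F). Ring E is thus a pentasubstituted hub with two benzylic stereocentres on neighbouring carbons, and the C4–E2' bond is flanked on both sides, which speaks against any late coupling at that position. Six stereocentres must be set, (2R,3S,4S) in ring C and (2R,3S,4S) in ring F. Within each ring one centre can steer the others: in ring C the C3 oxygen can direct an addition at C2 by chelation and the all-equatorial ring is the thermodynamic one, and in ring F the C2 aryl group can send a syn-dihydroxylation of a C3=C4 double bond to the opposite face. The two triads lie on opposite sides of a flat arene, so C3/C4 of ring C and C2 of ring F each need control by an external chiral reagent. The molecule has eleven hydroxyl groups, eight phenolic and six of these on two air-sensitive pyrogallol rings, and the C4 hydroxyl of ring F is a benzylic alcohol para to the ring D oxygen that ionises in acid, so the unmasking has to be one late, neutral operation. The enabling feature is that C4 of ring C sits on C4a of ring A, ortho to the ring oxygen O1: ring A plus C4 is a latent o-quinone methide, and C2, C3 and the C3 oxygen are the carbonyl carbon, α-carbon and ether oxygen of an alkoxyacetaldehyde, so one [4+2] annulation can form C3–C4 and O1–C2 with ring E already in place.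

## Retrosynthesis

**Cut 1, nine O–benzyl bonds (24 to 23).** All eight phenols and the ring C hydroxyl are carried as benzyl ethers, so 24 is released by one hydrogenolysis without acid, base or fluoride near the pyrogallol rings or the ionisable C4 hydroxyl of ring F. Silyl or acetal protection would need fluoride or acid at the end and was set aside. The price is that the benzylic C–O bonds of 23 must survive the hydrogenolysis.

**Cut 2, the C3–O and C4–O bonds of ring F (23 to 22).** A syn-dihydroxylation can only give the 3,4-cis diol, and the C2 aryl group of a 2H-chromene sends the oxidant to the other face, which is the 2,3-trans-3,4-cis pattern required. Reduction of a 3-hydroxyflavan-4-one, the neighbouring option, tends towards the 3,4-trans diol. Chromene 22 has one stereocentre in ring F instead of three.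

**Cut 3, the C3=C4 bond of ring F (22 to 21).** Ring closure by olefin metathesis fixes the substitution pattern of ring D through the choice of the vinylphenol. A Friedel–Crafts closure of C4–C4a would have to choose between two activated positions of a resorcinol ether. Diene 21 is open-chain at ring F; the forward step only has to leave the ether stereocentre, the later C2 of ring F, untouched.

**Cut 4, O1–C2 of ring F, then C2–C3 of ring F, then the formyl carbon (21 to 19 and 20, 19 to 18, 18 to 16).** The aryl ether is made from allylic alcohol 19 and vinylphenol 20 with inversion, 19 from aldehyde 18 by a ligand-controlled vinyl addition, and 18 from bromide 16 by halogen–metal exchange and formylation. Because ring E separates this centre from the ring C triad, a chiral ligand is preferred to any reliance on the resident centres. Bromine is the placeholder at E1' because it is small, inert to everything before this point and converted in one step. Phenol 20 comes from 4 by methylenation.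

**Cut 5, O1–C2 of ring C and the C2–ring B bond (16 to 15, 15 to 13 and 14).** Ring B is added as Grignard reagent 14 to the masked aldehyde of lactol 13. The C3 benzyloxy group can chelate magnesium and direct the addition to the syn carbinol 15, and closure by the ring A phenol with inversion then gives the 2,3-trans flavan. Closure through a benzylic cation would end in the same all-equatorial ring, so the plan does not depend on perfect chelation control. Reagent 14 is made from bromide 3, which also supplies ring E.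

**Cut 6, C3–C4 and O1–C2 of ring C (13 to 9 and 10).** This is the disconnection the structure invites. Attaching ring E to a preformed flavan C4 cation would ask a bromopyrogallol ether to react at its most hindered position. The annulation instead has the bond to ring E in place beforehand and creates C3 and C4 together under one chiral amine. Sulfone 9 is racemic and its stereocentre is erased on the way to the o-quinone methide 11; 10 is a commercial two-carbon unit that brings the C3 oxygen already protected. The forward reaction must release 11 under conditions the enamine 12 tolerates and must overcome the shielding of the methide carbon by ring E. A small ortho placeholder, a reversible sulfinate reservoir and an excess of 10 are chosen to help.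

**Cut 7, the C–S bond, the allyl ether and the C4–E2' bond (9 to 7, 7 to 6 and 5, then to 3, 2, 1 and 4).** The crowded C4–E2' bond is formed as the addition of aryllithium 6 to aldehyde 5; 6 is obtained from 3 by deprotonation between bromine and a benzyloxy group. A carbonyl addition is the least demanding way to bond a doubly flanked aryl carbon, and using 6 directly saves a detour through a ring E aldehyde and a ring A organometallic. Compound 5 is the allyl ether of commercial 4, and 3 comes from commercial 1 through triol 2. Two building blocks, 3 and 4, thus supply four of the five aromatic rings.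

## Roads not taken

**Alternative 1:** Ring-closing metathesis to a flavene as the strategic step. The cut is the C3=C4 bond of ring F: diene A1 would be closed by RuCl2(=CHPh)(PCy3)(H2IMes), the second-generation Grubbs catalyst, to flavene A2, and osmylation would follow.
- Merits: the closure is reliable, it fixes the ring D substitution pattern without ambiguity, and it prepares the cis-diol with the right relation to C2.
- Weak points: it concerns ring F only. A1 already contains the whole upper 4-arylflavan with its three stereocentres, the crowded C4–E2' bond and the ether stereocentre, so the hard questions are postponed.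
- Comparison: as a way to close ring F it is as good as anything available, and the chosen plan adopts it unchanged (A1 and A2 are the same compounds as 21 and 22, steps 13 and 14). What the chosen plan adds is an answer for ring C; what it shares is the need to set C2 of ring F by reagent control (steps 10 and 12).

**Alternative 2:** Ring B p-quinone methide trapped by the ring A phenol. The cut is O1–C2 of ring C. Ag2O would oxidise the 4-hydroxy-3,5-bis(benzyloxy)benzyl group of the open-chain precursor A3 to the p-quinone methide A4, and the ring A phenol would add to the methide carbon to give flavan-3-ol A5.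
- Merits: the closure is neutral and reversible, so the 2,3-trans ring should form under thermodynamic control, with no alcohol to activate and no carbinol configuration to rely on.
- Weak points: A3 already holds C3, C4 and ring E, so the hardest bond and two stereocentres are left unsolved. Ring B needs its own protection pattern with a free 4'-hydroxyl, so bromide 3 can no longer serve rings B and E alike, and that free phenol would compete in the later etherification for ring F. Ag2O also faces an electron-rich ring A phenol.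
- Comparison: for the O1–C2 closure alone this road is arguably milder and more surely trans than the Mitsunobu closure of step 8. The chosen plan sets against it that its closure has the same thermodynamic preference behind it, needs no extra protecting-group pattern, and follows a step that actually creates C3–C4.

**Alternative 3:** Ring E grown by furan–alkyne benzannulation. The cuts are E1'–E6' and E2'–E3'. The C4 ynoate A6 and 3,4-bis(benzyloxy)furan A7 would undergo [4+2] cycloaddition, and acid would open the oxygen bridge to give the 3-hydroxy-4,5-bis(benzyloxy)benzoate A8.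
- Merits: the crowded C4–aryl bond is never made, because ring E is built on C4. The ester at E1' is a handle for ring F, and bridge opening away from the ester-bearing carbon should place the phenol at E3'.
- Weak points: A6 needs a 3,4-trans 4-alkynylflavan, and its C4 hydrogen, γ to the ester, invites isomerisation to an allenoate with loss of configuration. A7 is an electron-rich, sensitive furan. Furan cycloadditions with a β-branched ynoate are slow and reversible. The bridge opening needs acid next to benzylic ethers. The free E3' phenol and the ester each cost further steps.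
- Comparison: this road is better in one respect, since it avoids bond formation at a doubly flanked position, the very point where step 6 is at risk. The chosen plan sets against it convergence, catalyst control of C3 and C4 in one step, a much shorter sequence and a fallback for step 6.

Key step: step 6

Assumption: the (E)-enamine of 10 is taken to react on the face remote from the CPh2OSiMe3 group, as enamines of α-alkyl aldehydes do, so the (R)-catalyst should lead to (3S,4S)-13 (the (S)-catalyst would be used if the sense proved opposite); 4 is taken as a commercial compound.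

## Route

Step 1
Reactants: 1 5-bromo-1,2,3-trimethoxybenzene
Product: 2 5-bromobenzene-1,2,3-triol
Conditions: BBr3, CH2Cl2, −78 °C to rt; H2O
Reagents that add atoms: none
Why: Lewis-acid ether cleavage: BBr3 binds each methoxy oxygen and bromide removes the methyl group by SN2; the aryl bromide is inert.

Step 2
Reactants: 2 5-bromobenzene-1,2,3-triol
Product: 3 1,2,3-tris(benzyloxy)-5-bromobenzene
Conditions: BnBr, K2CO3, DMF, 60 °C
Reagents that add atoms: benzyl bromide, BrCc1ccccc1
Why: Williamson ether synthesis on the three phenoxides; the air-sensitive triol is benzylated at once.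

Step 3
Reactants: 4 4-(benzyloxy)-2-hydroxybenzaldehyde
Product: 5 2-(allyloxy)-4-(benzyloxy)benzaldehyde
Conditions: allyl bromide, K2CO3, DMF, 50 °C
Reagents that add atoms: allyl bromide, C=CCBr
Why: Williamson ether synthesis; the allyl ether masks the ring A phenol through the organolithium step and can later be removed by zerovalent palladium without base.

Step 4
Reactants: 3 1,2,3-tris(benzyloxy)-5-bromobenzene; 5 2-(allyloxy)-4-(benzyloxy)benzaldehyde
Product: 7 rac-[2-(allyloxy)-4-(benzyloxy)phenyl][2,3,4-tris(benzyloxy)-6-bromophenyl]methanol, via aryllithium 6 (not isolated)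
Conditions: LiN(i-Pr)2, THF, −78 °C; then 5, −78 °C
Reagents that add atoms: none
Why: Directed ortho-lithiation: the hydrogen at C4 of 3 lies between bromine and a benzyloxy group and is the most acidic one, and at −78 °C the 2-bromoaryllithium 6 should neither lose LiBr nor attack a benzyl ether. Its 1,2-addition to 5 forms the crowded C4–E2' bond as a simple carbonyl addition; the carbinol is racemic, which does not matter because this centre becomes planar in step 6.

Step 5
Reactants: 7 rac-[2-(allyloxy)-4-(benzyloxy)phenyl][2,3,4-tris(benzyloxy)-6-bromophenyl]methanol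
Product: 9 rac-5-(benzyloxy)-2-{[2,3,4-tris(benzyloxy)-6-bromophenyl](4-methylbenzenesulfonyl)methyl}phenol, via O-allyl sulfone 8 (not isolated)
Conditions: p-TolSO2H (3 equiv), CH2Cl2, rt; then Pd(PPh3)4 (5 mol %), rt
Reagents that add atoms: p-toluenesulfinic acid, Cc1ccc(cc1)S(=O)O
Why: SN1 substitution: the 2,4-dialkoxy-stabilised diarylmethyl cation is captured at sulfur by the sulfinate. Tsuji–Trost deallylation follows, in which the same sulfinic acid traps the π-allyl palladium complex as allyl tolyl sulfone; the medium stays acidic, so the freed phenol cannot expel sulfinate prematurely.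

Step 6
Reactants: 9 rac-5-(benzyloxy)-2-{[2,3,4-tris(benzyloxy)-6-bromophenyl](4-methylbenzenesulfonyl)methyl}phenol; 10 benzyloxyacetaldehyde
Product: 13 (3S,4S)-3,7-bis(benzyloxy)-4-[2,3,4-tris(benzyloxy)-6-bromophenyl]chroman-2-ol (both C2 anomers), via o-quinone methide 11 (not isolated), via enamine 12 (not isolated)
Conditions: (R)-α,α-diphenylprolinol trimethylsilyl ether (20 mol %), 10 (3 equiv), NaHCO3, CH2Cl2/H2O, 0 °C to rt
Reagents that add atoms: water, O
Why: NaHCO3 deprotonates the phenol of 9 and the phenoxide expels p-toluenesulfinate (1,4-elimination) to give the o-quinone methide 11, which its 3-benzyloxy group stabilises as a vinylogous ester, while the amine condenses with 10 to the (E)-enamine 12. The enamine β-carbon adds to the methide carbon (conjugate addition, C3–C4), the re-formed phenoxide closes ring C on the iminium carbon (O1–C2, 6-exo-trig), and hydrolysis of the N,O-acetal releases lactol 13 and the amine. The closest known reaction is the enamine-catalysed formal [4+2] annulation of aldehydes with o-quinone methides released from 2-(sulfonylalkyl)phenols, applied here to an α-alkoxy aldehyde and a methide carbon bearing a 2,6-disubstituted aryl group. C3 is set by the catalyst, whose CPh2OSiMe3 group shields one enamine face so that the methide is attacked from the other. C4 is set by the relative topicity of the two π-systems: the (E)-methide approaches with its carbonyl oxygen near the enamine nitrogen, which translates into the 3,4-trans chroman, and C2 is left as an anomeric mixture to be corrected in steps 7 and 8. The step needs enantioselectivity and 3,4-trans selectivity; the substrate contributes the (E)-geometry of 11, in which the twisted ring E avoids the carbonyl oxygen, and a single electrophilic site. The slow addition expected at this crowded carbon should be tolerable because sulfinate re-adds reversibly, the hindered methide is not prone to dimerise, and excess 10 keeps the enamine concentration up.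

Step 7
Reactants: 13 (3S,4S)-3,7-bis(benzyloxy)-4-[2,3,4-tris(benzyloxy)-6-bromophenyl]chroman-2-ol; 3 1,2,3-tris(benzyloxy)-5-bromobenzene
Product: 15 (1S,2S,3S)-2-(benzyloxy)-3-[4-(benzyloxy)-2-hydroxyphenyl]-3-[2,3,4-tris(benzyloxy)-6-bromophenyl]-1-[3,4,5-tris(benzyloxy)phenyl]propan-1-ol, via Grignard reagent 14 (not isolated)
Conditions: 3, Mg, THF, 40 °C; then 13, THF, 0 °C to rt
Reagents that add atoms: none
Why: Grignard addition to a lactol: one equivalent of 14 deprotonates 13, the magnesium lactolate opens to the phenoxide aldehyde, and a further equivalent adds to the carbonyl group. Magnesium bridges the carbonyl oxygen and the C3 benzyloxy oxygen, and the aryl group enters the five-membered chelate anti to the bulky diarylmethyl substituent, which should give the 1,2-syn (1S) carbinol.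

Step 8
Reactants: 15 (1S,2S,3S)-2-(benzyloxy)-3-[4-(benzyloxy)-2-hydroxyphenyl]-3-[2,3,4-tris(benzyloxy)-6-bromophenyl]-1-[3,4,5-tris(benzyloxy)phenyl]propan-1-ol
Product: 16 (2R,3S,4S)-3,7-bis(benzyloxy)-4-[2,3,4-tris(benzyloxy)-6-bromophenyl]-2-[3,4,5-tris(benzyloxy)phenyl]chromane
Conditions: PPh3, DIAD, THF, 0 °C to rt
Reagents that add atoms: none
Why: Intramolecular Mitsunobu etherification (6-exo-tet): the ring A phenol displaces the activated benzylic oxygen with inversion, turning the syn carbinol into the 2,3-trans flavan with C2 (R). Any ionisation of the benzylic oxyphosphonium would still close to the all-equatorial 2,3-trans-3,4-trans ring, so both pathways converge.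

Step 9
Reactants: 16 (2R,3S,4S)-3,7-bis(benzyloxy)-4-[2,3,4-tris(benzyloxy)-6-bromophenyl]-2-[3,4,5-tris(benzyloxy)phenyl]chromane
Product: 18 3,4,5-tris(benzyloxy)-2-[(2R,3S,4S)-3,7-bis(benzyloxy)-2-[3,4,5-tris(benzyloxy)phenyl]chroman-4-yl]benzaldehyde, via aryllithium 17 (not isolated)
Conditions: n-BuLi, THF, −78 °C; then DMF, −78 to 0 °C
Reagents that add atoms: N,N-dimethylformamide, CN(C)C=O
Why: Bromine–lithium exchange is faster at −78 °C than deprotonation of any benzylic position, and aryllithium 17 is formylated by DMF (Bouveault aldehyde synthesis). The aldehyde appears only on work-up, so it is not attacked twice.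

Step 10
Reactants: 18 3,4,5-tris(benzyloxy)-2-[(2R,3S,4S)-3,7-bis(benzyloxy)-2-[3,4,5-tris(benzyloxy)phenyl]chroman-4-yl]benzaldehyde
Product: 19 (1R)-1-{3,4,5-tris(benzyloxy)-2-[(2R,3S,4S)-3,7-bis(benzyloxy)-2-[3,4,5-tris(benzyloxy)phenyl]chroman-4-yl]phenyl}prop-2-en-1-ol
Conditions: Zn(CH=CH2)2 (from CH2=CHMgBr and ZnCl2), (2R)-3-exo-morpholinoisoborneol [(+)-MIB] (20 mol %), toluene, 0 °C
Reagents that add atoms: divinylzinc, C=C[Zn]C=C
Why: Ligand-accelerated addition of an alkenylzinc reagent to an aldehyde: the zinc aminoalkoxide binds the aldehyde and a second zinc species and delivers the vinyl group to the Re face, which gives the (1R) alcohol. The (+)-ligand is the mirror image of the one that sends carbon groups to the Si face of aryl aldehydes; ligand control is used because the resident stereocentres lie across ring E.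

Step 11
Reactants: 4 4-(benzyloxy)-2-hydroxybenzaldehyde
Product: 20 5-(benzyloxy)-2-ethenylphenol
Conditions: Ph3PCH3Br, KOt-Bu (2.2 equiv), THF, 0 °C to rt
Reagents that add atoms: methyltriphenylphosphonium bromide, C[P+](c1ccccc1)(c1ccccc1)c1ccccc1.[Br-]
Why: Wittig methylenation; one equivalent of base is consumed by the phenol and the phenoxide aldehyde still reacts with the unstabilised ylide. The electron-rich vinylphenol is used freshly prepared.

Step 12
Reactants: 19 (1R)-1-{3,4,5-tris(benzyloxy)-2-[(2R,3S,4S)-3,7-bis(benzyloxy)-2-[3,4,5-tris(benzyloxy)phenyl]chroman-4-yl]phenyl}prop-2-en-1-ol; 20 5-(benzyloxy)-2-ethenylphenol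
Product: 21 (2R,3S,4S)-3,7-bis(benzyloxy)-4-{2,3,4-tris(benzyloxy)-6-[(1S)-1-[5-(benzyloxy)-2-ethenylphenoxy]prop-2-en-1-yl]phenyl}-2-[3,4,5-tris(benzyloxy)phenyl]chromane
Conditions: PPh3, DIAD, toluene, 0 °C
Reagents that add atoms: none
Why: Intermolecular Mitsunobu etherification: the phenol protonates the betaine and displaces the oxyphosphonium group of the secondary carbinol with inversion, (1R) to (1S). The carbinol has no β-hydrogen to eliminate, and the 3,4,5-trialkoxyaryl group, whose para oxygen is twisted by its neighbours, stabilises a cation only moderately, which favours the SN2 path.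

Step 13
Reactants: 21 (2R,3S,4S)-3,7-bis(benzyloxy)-4-{2,3,4-tris(benzyloxy)-6-[(1S)-1-[5-(benzyloxy)-2-ethenylphenoxy]prop-2-en-1-yl]phenyl}-2-[3,4,5-tris(benzyloxy)phenyl]chromane
Product: 22 (2R,3S,4S)-3,7-bis(benzyloxy)-4-{2,3,4-tris(benzyloxy)-6-[(2S)-7-(benzyloxy)-2H-chromen-2-yl]phenyl}-2-[3,4,5-tris(benzyloxy)phenyl]chromane
Conditions: RuCl2(=CHPh)(PCy3)(H2IMes) (5 mol %), CH2Cl2, 40 °C
Reagents that add atoms: none
Why: Ring-closing olefin metathesis of the styrene and the allylic vinyl group closes the six-membered ring F as a 2H-chromene with loss of ethene. No bond to the C2 stereocentre is touched.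

Step 14
Reactants: 22 (2R,3S,4S)-3,7-bis(benzyloxy)-4-{2,3,4-tris(benzyloxy)-6-[(2S)-7-(benzyloxy)-2H-chromen-2-yl]phenyl}-2-[3,4,5-tris(benzyloxy)phenyl]chromane
Product: 23 (2R,3S,4S)-7-(benzyloxy)-2-{3,4,5-tris(benzyloxy)-2-[(2R,3S,4S)-3,7-bis(benzyloxy)-2-[3,4,5-tris(benzyloxy)phenyl]chroman-4-yl]phenyl}chromane-3,4-diol
Conditions: OsO4 (5 mol %), NMO, acetone/H2O, rt
Reagents that add atoms: osmium tetroxide, O=[Os](=O)(=O)=O; N-methylmorpholine N-oxide, C[N+]1([O-])CCOCC1; water, O
Why: Catalytic syn-dihydroxylation (Upjohn conditions): the osmate ester forms on the face of the cis-alkene opposite the bulky C2 aryl group, so the two hydroxyl groups are cis to each other and the C3 hydroxyl is trans to ring E, (2R,3S,4S). NMO reoxidises osmium and no other alkene is present.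

Step 15
Reactants: 23 (2R,3S,4S)-7-(benzyloxy)-2-{3,4,5-tris(benzyloxy)-2-[(2R,3S,4S)-3,7-bis(benzyloxy)-2-[3,4,5-tris(benzyloxy)phenyl]chroman-4-yl]phenyl}chromane-3,4-diol
Product: 24 (2R,3S,4S)-2-{3,4,5-trihydroxy-2-[(2R,3S,4S)-3,7-dihydroxy-2-(3,4,5-trihydroxyphenyl)chroman-4-yl]phenyl}chromane-3,4,7-triol
Conditions: H2 (1 atm), Pd(OH)2/C, THF/EtOAc, rt
Reagents that add atoms: none
Why: Heterogeneous hydrogenolysis cleaves the eight aryl benzyl ethers and the C3 alkyl benzyl ether. A neutral, non-nucleophilic solvent and atmospheric pressure are chosen so that the ring benzylic C–O bonds, which lack acid activation, should stay intact; the product is handled under argon.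

## Compound list

1 | 5-bromo-1,2,3-trimethoxybenzene | COc1cc(Br)cc(OC)c1OC | starting material
2 | 5-bromobenzene-1,2,3-triol | Oc1cc(Br)cc(O)c1O | intermediate
3 | 1,2,3-tris(benzyloxy)-5-bromobenzene | Brc1cc(OCc2ccccc2)c(OCc2ccccc2)c(OCc2ccccc2)c1 | intermediate
4 | 4-(benzyloxy)-2-hydroxybenzaldehyde | O=Cc1ccc(OCc2ccccc2)cc1O | starting material
5 | 2-(allyloxy)-4-(benzyloxy)benzaldehyde | O=Cc1ccc(OCc2ccccc2)cc1OCC=C | intermediate
6 | [2,3,4-tris(benzyloxy)-6-bromophenyl]lithium | [Li]c1c(Br)cc(OCc2ccccc2)c(OCc2ccccc2)c1OCc1ccccc1 | intermediate (not isolated)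
7 | rac-[2-(allyloxy)-4-(benzyloxy)phenyl][2,3,4-tris(benzyloxy)-6-bromophenyl]methanol | OC(c1ccc(OCc2ccccc2)cc1OCC=C)c1c(Br)cc(OCc2ccccc2)c(OCc2ccccc2)c1OCc1ccccc1 | intermediate
8 | rac-2-(allyloxy)-4-(benzyloxy)-1-{[2,3,4-tris(benzyloxy)-6-bromophenyl](4-methylbenzenesulfonyl)methyl}benzene | Cc1ccc(cc1)S(=O)(=O)C(c1ccc(OCc2ccccc2)cc1OCC=C)c1c(Br)cc(OCc2ccccc2)c(OCc2ccccc2)c1OCc1ccccc1 | intermediate (not isolated)
9 | rac-5-(benzyloxy)-2-{[2,3,4-tris(benzyloxy)-6-bromophenyl](4-methylbenzenesulfonyl)methyl}phenol | Cc1ccc(cc1)S(=O)(=O)C(c1ccc(OCc2ccccc2)cc1O)c1c(Br)cc(OCc2ccccc2)c(OCc2ccccc2)c1OCc1ccccc1 | intermediate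
10 | benzyloxyacetaldehyde | O=CCOCc1ccccc1 | starting material
11 | (E)-3-(benzyloxy)-6-{[2,3,4-tris(benzyloxy)-6-bromophenyl]methylidene}cyclohexa-2,4-dien-1-one | O=C1C=C(OCc2ccccc2)C=C/C1=C\c3c(Br)cc(OCc2ccccc2)c(OCc2ccccc2)c3OCc2ccccc2 | intermediate (not isolated)
12 | (R)-1-[(E)-2-(benzyloxy)ethenyl]-2-[diphenyl(trimethylsilyloxy)methyl]pyrrolidine | C[Si](C)(C)OC(c1ccccc1)(c1ccccc1)[C@H]1CCCN1/C=C/OCc1ccccc1 | intermediate (not isolated)
13 | (3S,4S)-3,7-bis(benzyloxy)-4-[2,3,4-tris(benzyloxy)-6-bromophenyl]chroman-2-ol (both C2 anomers) | O(Cc1ccccc1)c1ccc2c(c1)OC(O)[C@@H](OCc1ccccc1)[C@@H]2c1c(Br)cc(OCc2ccccc2)c(OCc2ccccc2)c1OCc1ccccc1 | intermediate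
14 | [3,4,5-tris(benzyloxy)phenyl]magnesium bromide | Br[Mg]c1cc(OCc2ccccc2)c(OCc2ccccc2)c(OCc2ccccc2)c1 | intermediate (not isolated)
15 | (1S,2S,3S)-2-(benzyloxy)-3-[4-(benzyloxy)-2-hydroxyphenyl]-3-[2,3,4-tris(benzyloxy)-6-bromophenyl]-1-[3,4,5-tris(benzyloxy)phenyl]propan-1-ol | O[C@@H](c1cc(OCc2ccccc2)c(OCc2ccccc2)c(OCc2ccccc2)c1)[C@@H](OCc1ccccc1)[C@@H](c1ccc(OCc2ccccc2)cc1O)c1c(Br)cc(OCc2ccccc2)c(OCc2ccccc2)c1OCc1ccccc1 | intermediate
16 | (2R,3S,4S)-3,7-bis(benzyloxy)-4-[2,3,4-tris(benzyloxy)-6-bromophenyl]-2-[3,4,5-tris(benzyloxy)phenyl]chromane | O(Cc1ccccc1)c1ccc2c(c1)O[C@H](c1cc(OCc3ccccc3)c(OCc3ccccc3)c(OCc3ccccc3)c1)[C@@H](OCc1ccccc1)[C@@H]2c1c(Br)cc(OCc2ccccc2)c(OCc2ccccc2)c1OCc1ccccc1 | intermediate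
17 | {3,4,5-tris(benzyloxy)-2-[(2R,3S,4S)-3,7-bis(benzyloxy)-2-[3,4,5-tris(benzyloxy)phenyl]chroman-4-yl]phenyl}lithium | O(Cc1ccccc1)c1ccc2c(c1)O[C@H](c1cc(OCc3ccccc3)c(OCc3ccccc3)c(OCc3ccccc3)c1)[C@@H](OCc1ccccc1)[C@@H]2c1c([Li])cc(OCc2ccccc2)c(OCc2ccccc2)c1OCc1ccccc1 | intermediate (not isolated)
18 | 3,4,5-tris(benzyloxy)-2-[(2R,3S,4S)-3,7-bis(benzyloxy)-2-[3,4,5-tris(benzyloxy)phenyl]chroman-4-yl]benzaldehyde | O(Cc1ccccc1)c1ccc2c(c1)O[C@H](c1cc(OCc3ccccc3)c(OCc3ccccc3)c(OCc3ccccc3)c1)[C@@H](OCc1ccccc1)[C@@H]2c1c(C=O)cc(OCc2ccccc2)c(OCc2ccccc2)c1OCc1ccccc1 | intermediate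
19 | (1R)-1-{3,4,5-tris(benzyloxy)-2-[(2R,3S,4S)-3,7-bis(benzyloxy)-2-[3,4,5-tris(benzyloxy)phenyl]chroman-4-yl]phenyl}prop-2-en-1-ol | O(Cc1ccccc1)c1ccc2c(c1)O[C@H](c1cc(OCc3ccccc3)c(OCc3ccccc3)c(OCc3ccccc3)c1)[C@@H](OCc1ccccc1)[C@@H]2c1c([C@@H](C=C)O)cc(OCc2ccccc2)c(OCc2ccccc2)c1OCc1ccccc1 | intermediate
20 | 5-(benzyloxy)-2-ethenylphenol | C=Cc1ccc(OCc2ccccc2)cc1O | intermediate
21 | (2R,3S,4S)-3,7-bis(benzyloxy)-4-{2,3,4-tris(benzyloxy)-6-[(1S)-1-[5-(benzyloxy)-2-ethenylphenoxy]prop-2-en-1-yl]phenyl}-2-[3,4,5-tris(benzyloxy)phenyl]chromane | O(Cc1ccccc1)c1ccc2c(c1)O[C@H](c1cc(OCc3ccccc3)c(OCc3ccccc3)c(OCc3ccccc3)c1)[C@@H](OCc1ccccc1)[C@@H]2c1c([C@H](C=C)Oc2cc(OCc3ccccc3)ccc2C=C)cc(OCc2ccccc2)c(OCc2ccccc2)c1OCc1ccccc1 | intermediate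
22 | (2R,3S,4S)-3,7-bis(benzyloxy)-4-{2,3,4-tris(benzyloxy)-6-[(2S)-7-(benzyloxy)-2H-chromen-2-yl]phenyl}-2-[3,4,5-tris(benzyloxy)phenyl]chromane | O(Cc1ccccc1)c1ccc2c(c1)O[C@H](c1cc(OCc3ccccc3)c(OCc3ccccc3)c(OCc3ccccc3)c1)[C@@H](OCc1ccccc1)[C@@H]2c1c([C@H]2Oc3cc(OCc4ccccc4)ccc3C=C2)cc(OCc2ccccc2)c(OCc2ccccc2)c1OCc1ccccc1 | intermediate
23 | (2R,3S,4S)-7-(benzyloxy)-2-{3,4,5-tris(benzyloxy)-2-[(2R,3S,4S)-3,7-bis(benzyloxy)-2-[3,4,5-tris(benzyloxy)phenyl]chroman-4-yl]phenyl}chromane-3,4-diol | O(Cc1ccccc1)c1ccc2c(c1)O[C@H](c1cc(OCc3ccccc3)c(OCc3ccccc3)c(OCc3ccccc3)c1)[C@@H](OCc1ccccc1)[C@@H]2c1c([C@H]2Oc3cc(OCc4ccccc4)ccc3[C@H](O)[C@@H]2O)cc(OCc2ccccc2)c(OCc2ccccc2)c1OCc1ccccc1 | intermediate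
24 | (2R,3S,4S)-2-{3,4,5-trihydroxy-2-[(2R,3S,4S)-3,7-dihydroxy-2-(3,4,5-trihydroxyphenyl)chroman-4-yl]phenyl}chromane-3,4,7-triol | Oc1ccc2c(c1)O[C@H](c1cc(O)c(O)c(O)c1)[C@@H](O)[C@@H]2c1c([C@H]2Oc3cc(O)ccc3[C@H](O)[C@@H]2O)cc(O)c(O)c1O | target

## Step count and least certain steps

Total: 15 steps. Longest linear sequence: 13 steps (steps 1, 2, 4, 5, 6, 7, 8, 9, 10, 12, 13, 14 and 15, from 1 to 24).

**Step 6 (key step).** The carbon–carbon bond formation may be too slow, because the ortho bromine and benzyloxy group of the perpendicular ring E screen both faces of the methide carbon. The enamine would then be consumed by self-condensation of 10, the methide would return to 9 or add water, and facial selectivity could erode where ring E meets the CPh2OSiMe3 group. The fallback sets out from 9 and comes back at 13. It replaces the bulky enamine by a compact, charged nucleophile under auxiliary control: two equivalents of the sodium enolate of (R)-4-benzyl-3-[(benzyloxy)acetyl]oxazolidin-2-one (NaN(SiMe3)2, THF, −78 °C) release the methide from 9 and add to it, and the phenoxide so formed lactonises on the imide carbonyl with loss of the oxazolidinone. This should give the dihydrocoumarin (3S,4S)-3,7-bis(benzyloxy)-4-[2,3,4-tris(benzyloxy)-6-bromophenyl]chroman-2-one F1, with C3 set by the benzyl group of the auxiliary and any 3,4-cis lactone removed by chromatography. Reduction of F1 with i-Bu2AlH in CH2Cl2 at −78 °C would give 13.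

**Step 10.** Facial selectivity at the new carbinol may be poor if the ligand and the resident flavan stereocentres are mismatched, or the hindered aldehyde may react slowly enough for the unligated background addition to compete. The fallback sets out from 18 and comes back at 19. CH2=CHMgBr is added without control to give 19 together with its epimer (1S)-1-{3,4,5-tris(benzyloxy)-2-[(2R,3S,4S)-3,7-bis(benzyloxy)-2-[3,4,5-tris(benzyloxy)phenyl]chroman-4-yl]phenyl}prop-2-en-1-ol F2. Dess–Martin periodinane oxidises the mixture to the aryl vinyl ketone 1-{3,4,5-tris(benzyloxy)-2-[(2R,3S,4S)-3,7-bis(benzyloxy)-2-[3,4,5-tris(benzyloxy)phenyl]chroman-4-yl]phenyl}prop-2-en-1-one F3. CBS reduction of F3 with (S)-2-methyl-CBS-oxazaborolidine and catecholborane at −78 °C, the aryl group acting as the large substituent, should then return 19.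

**Step 12.** The activated oxyphosphonium may ionise, with loss of configuration, or the phenol may attack the alkene terminus (SN2') to give the linear cinnamyl ether; both are encouraged by the bulky ortho substituent, which slows direct displacement. The fallback sets out from 18 and comes back at 21, bypassing steps 10 and 12, and makes the C–O bond at an allyl-metal intermediate instead of by displacement. Horner–Wadsworth–Emmons olefination (triethyl phosphonoacetate, NaH, THF) gives ethyl (2E)-3-{3,4,5-tris(benzyloxy)-2-[(2R,3S,4S)-3,7-bis(benzyloxy)-2-[3,4,5-tris(benzyloxy)phenyl]chroman-4-yl]phenyl}prop-2-enoate F4. Reduction with i-Bu2AlH gives the allylic alcohol (2E)-3-{3,4,5-tris(benzyloxy)-2-[(2R,3S,4S)-3,7-bis(benzyloxy)-2-[3,4,5-tris(benzyloxy)phenyl]chroman-4-yl]phenyl}prop-2-en-1-ol F5, and ClCO2Me with pyridine gives methyl (2E)-3-{3,4,5-tris(benzyloxy)-2-[(2R,3S,4S)-3,7-bis(benzyloxy)-2-[3,4,5-tris(benzyloxy)phenyl]chroman-4-yl]phenyl}prop-2-en-1-yl carbonate F6. Branch-selective allylic etherification of F6 with the lithium salt of 20, catalysed by [Ir(cod)Cl]2 and a chiral phosphoramidite ligand of the enantiomer that leads to the (S) ether, would give 21.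

**Step 15.** Once the para 7-hydroxyl of ring D is unveiled, the benzylic C4 hydroxyl of ring F may be lost by hydrogenolysis through a quinone methide, or the product may self-condense if traces of acid build up on the catalyst. The fallback sets out from 23 and comes back at 24. The cis-diol is tied up with t-Bu2Si(OTf)2 and 2,6-lutidine as the 3,4-O-(di-tert-butylsilanediyl) derivative of 23 F7. Hydrogenolysis (H2, Pd(OH)2/C, THF/EtOAc) then gives the 3,4-O-(di-tert-butylsilanediyl) derivative of 24 F8, in which the C4 oxygen can no longer leave as water. HF·pyridine in THF/pyridine at 0 °C removes the silylene group and gives 24.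

## Further compounds

F1 | step 6 | (3S,4S)-3,7-bis(benzyloxy)-4-[2,3,4-tris(benzyloxy)-6-bromophenyl]chroman-2-one | O(Cc1ccccc1)c1ccc2c(c1)OC(=O)[C@@H](OCc1ccccc1)[C@@H]2c1c(Br)cc(OCc2ccccc2)c(OCc2ccccc2)c1OCc1ccccc1
F2 | step 10 | (1S)-1-{3,4,5-tris(benzyloxy)-2-[(2R,3S,4S)-3,7-bis(benzyloxy)-2-[3,4,5-tris(benzyloxy)phenyl]chroman-4-yl]phenyl}prop-2-en-1-ol | O(Cc1ccccc1)c1ccc2c(c1)O[C@H](c1cc(OCc3ccccc3)c(OCc3ccccc3)c(OCc3ccccc3)c1)[C@@H](OCc1ccccc1)[C@@H]2c1c([C@H](C=C)O)cc(OCc2ccccc2)c(OCc2ccccc2)c1OCc1ccccc1
F3 | step 10 | 1-{3,4,5-tris(benzyloxy)-2-[(2R,3S,4S)-3,7-bis(benzyloxy)-2-[3,4,5-tris(benzyloxy)phenyl]chroman-4-yl]phenyl}prop-2-en-1-one | O(Cc1ccccc1)c1ccc2c(c1)O[C@H](c1cc(OCc3ccccc3)c(OCc3ccccc3)c(OCc3ccccc3)c1)[C@@H](OCc1ccccc1)[C@@H]2c1c(C(=O)C=C)cc(OCc2ccccc2)c(OCc2ccccc2)c1OCc1ccccc1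
F4 | step 12 | ethyl (2E)-3-{3,4,5-tris(benzyloxy)-2-[(2R,3S,4S)-3,7-bis(benzyloxy)-2-[3,4,5-tris(benzyloxy)phenyl]chroman-4-yl]phenyl}prop-2-enoate | O(Cc1ccccc1)c1ccc2c(c1)O[C@H](c1cc(OCc3ccccc3)c(OCc3ccccc3)c(OCc3ccccc3)c1)[C@@H](OCc1ccccc1)[C@@H]2c1c(/C=C/C(=O)OCC)cc(OCc2ccccc2)c(OCc2ccccc2)c1OCc1ccccc1
F5 | step 12 | (2E)-3-{3,4,5-tris(benzyloxy)-2-[(2R,3S,4S)-3,7-bis(benzyloxy)-2-[3,4,5-tris(benzyloxy)phenyl]chroman-4-yl]phenyl}prop-2-en-1-ol | O(Cc1ccccc1)c1ccc2c(c1)O[C@H](c1cc(OCc3ccccc3)c(OCc3ccccc3)c(OCc3ccccc3)c1)[C@@H](OCc1ccccc1)[C@@H]2c1c(/C=C/CO)cc(OCc2ccccc2)c(OCc2ccccc2)c1OCc1ccccc1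
F6 | step 12 | methyl (2E)-3-{3,4,5-tris(benzyloxy)-2-[(2R,3S,4S)-3,7-bis(benzyloxy)-2-[3,4,5-tris(benzyloxy)phenyl]chroman-4-yl]phenyl}prop-2-en-1-yl carbonate | O(Cc1ccccc1)c1ccc2c(c1)O[C@H](c1cc(OCc3ccccc3)c(OCc3ccccc3)c(OCc3ccccc3)c1)[C@@H](OCc1ccccc1)[C@@H]2c1c(/C=C/COC(=O)OC)cc(OCc2ccccc2)c(OCc2ccccc2)c1OCc1ccccc1
F7 | step 15 | 3,4-O-(di-tert-butylsilanediyl) derivative of 23 | O(Cc1ccccc1)c1ccc2c(c1)O[C@H](c1cc(OCc3ccccc3)c(OCc3ccccc3)c(OCc3ccccc3)c1)[C@@H](OCc1ccccc1)[C@@H]2c1c([C@H]2Oc3cc(OCc4ccccc4)ccc3[C@H](O[Si]4(C(C)(C)C)C(C)(C)C)[C@@H]2O4)cc(OCc2ccccc2)c(OCc2ccccc2)c1OCc1ccccc1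
F8 | step 15 | 3,4-O-(di-tert-butylsilanediyl) derivative of 24 | Oc1ccc2c(c1)O[C@H](c1cc(O)c(O)c(O)c1)[C@@H](O)[C@@H]2c1c([C@H]2Oc3cc(O)ccc3[C@H](O[Si]4(C(C)(C)C)C(C)(C)C)[C@@H]2O4)cc(O)c(O)c1O
A1 | alternative 1 | aryl allyl ether diene, identical with 21 | O(Cc1ccccc1)c1ccc2c(c1)O[C@H](c1cc(OCc3ccccc3)c(OCc3ccccc3)c(OCc3ccccc3)c1)[C@@H](OCc1ccccc1)[C@@H]2c1c([C@H](C=C)Oc2cc(OCc3ccccc3)ccc2C=C)cc(OCc2ccccc2)c(OCc2ccccc2)c1OCc1ccccc1
A2 | alternative 1 | upper flavan carrying the lower unit as a (2S)-2-aryl-2H-chromene, identical with 22 | O(Cc1ccccc1)c1ccc2c(c1)O[C@H](c1cc(OCc3ccccc3)c(OCc3ccccc3)c(OCc3ccccc3)c1)[C@@H](OCc1ccccc1)[C@@H]2c1c([C@H]2Oc3cc(OCc4ccccc4)ccc3C=C2)cc(OCc2ccccc2)c(OCc2ccccc2)c1OCc1ccccc1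
A3 | alternative 2 | (2R,3S)-3-[4-(benzyloxy)-2-hydroxyphenyl]-3-[2,3,4-tris(benzyloxy)-6-bromophenyl]-1-[3,5-bis(benzyloxy)-4-hydroxyphenyl]propan-2-ol | Oc1c(OCc2ccccc2)cc(C[C@@H](O)[C@@H](c2ccc(OCc3ccccc3)cc2O)c2c(Br)cc(OCc3ccccc3)c(OCc3ccccc3)c2OCc2ccccc2)cc1OCc1ccccc1
A4 | alternative 2 | p-quinone methide of A3: 2,6-bis(benzyloxy)-4-(3,3-diaryl-2-hydroxypropylidene)cyclohexa-2,5-dien-1-one with the two sp3 centres as in A3 | O=C1C(OCc2ccccc2)=CC(=C[C@@H](O)[C@@H](c2ccc(OCc3ccccc3)cc2O)c2c(Br)cc(OCc3ccccc3)c(OCc3ccccc3)c2OCc2ccccc2)C=C1OCc1ccccc1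
A5 | alternative 2 | (2R,3S,4S)-7-(benzyloxy)-2-[3,5-bis(benzyloxy)-4-hydroxyphenyl]-4-[2,3,4-tris(benzyloxy)-6-bromophenyl]chroman-3-ol | O(Cc1ccccc1)c1ccc2c(c1)O[C@H](c1cc(OCc3ccccc3)c(O)c(OCc3ccccc3)c1)[C@@H](O)[C@@H]2c1c(Br)cc(OCc2ccccc2)c(OCc2ccccc2)c1OCc1ccccc1
A6 | alternative 3 | methyl 3-[(2R,3S,4R)-3,7-bis(benzyloxy)-2-[3,4,5-tris(benzyloxy)phenyl]chroman-4-yl]prop-2-ynoate | O(Cc1ccccc1)c1ccc2c(c1)O[C@H](c1cc(OCc3ccccc3)c(OCc3ccccc3)c(OCc3ccccc3)c1)[C@@H](OCc1ccccc1)[C@@H]2C#CC(=O)OC
A7 | alternative 3 | 3,4-bis(benzyloxy)furan | o1cc(OCc2ccccc2)c(OCc2ccccc2)c1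
A8 | alternative 3 | methyl 4,5-bis(benzyloxy)-3-hydroxy-2-[(2R,3S,4S)-3,7-bis(benzyloxy)-2-[3,4,5-tris(benzyloxy)phenyl]chroman-4-yl]benzoate | O(Cc1ccccc1)c1ccc2c(c1)O[C@H](c1cc(OCc3ccccc3)c(OCc3ccccc3)c(OCc3ccccc3)c1)[C@@H](OCc1ccccc1)[C@@H]2c1c(C(=O)OC)cc(OCc2ccccc2)c(OCc2ccccc2)c1O
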